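## Structural features

Daphnodorin D2 (17) is a flavone–flavan dimer joined through carbon. One half is an apigenin unit: benzo ring A fused to pyran-4-one ring C, a 4-hydroxyphenyl ring B on C2, and hydroxyls on C5 and C7. The other half is a 5,7,4'-trihydroxyflavan, that is, benzo ring A fused to a saturated dihydropyran ring C with a 4-hydroxyphenyl group on C2. A single sp2–sp2 bond runs from flavone C3 to flavan C8. It is flanked by flavone C2 (aryl) and C4 (carbonyl) on one side and by flavan C7–OH and C8a–O1 on the other, so all four ortho positions are filled. The only stereocentre is flavan C2 (S); its ring neighbours C3 and C4 are CH2 groups, so no stereocentres stand next to each other, but the crowded C3–C8 axis is a latent second stereo-element. The fragile spot is the flavan O1–C2 bond, a benzylic ether para to oxygen, which with the 4'-OH free opens through a para-quinone methide in base or a benzylic cation in acid, and either path racemises C2; the six phenols and two phloroglucinol-type rings are also easily oxidised and nucleophilic at their free C6/C8 positions. The real difficulty is the tetra-ortho-substituted inter-unit bond, which must form at flavan C8 and not at C6, whereas the stereocentre can be bought. The key step exploits flavan ring A: its C8 has oxygen on both ortho carbons (C7, C8a) and on the para carbon (C5), so this aryl group bridges and migrates easily in a cationic 1,2-shift and can be attached first to the unhindered future flavone C2, then moved to C3 from within the molecule.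

## Logic of the disconnections

**17 ⇒ 16.**
- Bonds: the six phenolic O–H groups are traced back to six O–CH2Ph bonds.
- Reason: one kind of protecting group falls in one neutral operation, so the freed 4'-hydroxyflavan never meets the acid or base that would open O1–C2.
- Gain: every earlier intermediate is non-phenolic, soluble and far less oxidisable.
- Demand: hydrogenolysis must cleave primary benzyl aryl ethers faster than the cyclic secondary benzylic O1–C2 bond and must leave the tetrasubstituted C2=C3 bond alone.

**16 ⇒ 13 + 14.**
- Bond: flavone C2 to ring B (C2–C1').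
- Reason: without this aryl group C2 is a CH, which is exactly what a chalcone rearrangement delivers. With C3 blocked, that C–H is the only vinylic and the most acidic C–H of the molecule.
- Gain: one of the four ortho substituents around the axis disappears and a commercial C6 unit is split off.
- Demand: C2 must be metalated without attack on the carbonyl or the benzylic CH2 groups, and cross-coupled next to a bulky neighbour.
- A C–H zincation/Negishi sequence is preferred to conjugate addition plus dehydrogenation. It is one operation instead of two, and it never has to place palladium on the fully substituted C3.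

**13 ⇒ 11 (through 12).**
- Bonds: flavone C3–flavan C8 and flavone O1–C2.
- Reason: the hindered bond is made by a shift from the adjacent carbon, so no two crowded partners have to find each other.
- Gain: the pyranone ring opens, the flavan moves to a sterically free CH terminus, and the problem becomes an enone synthesis.
- Demand: the oxidant must attack the alkene and not the arenes, the flavan ring must be the group that moves, and ring closure must proceed under acid mild enough for O1–C2.
- Design of 11: the 2'-OH is kept free so that a trace of acid suffices for closure, since any acid-labile mask would need harsher treatment. The 4'-oxygen of the flavan is benzylated.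

**11 ⇒ 8 + 10.**
- Bond: the enone Cα=Cβ.
- Reason: it is the natural aldol seam, and it divides the molecule into halves of similar size.
- Gain: full convergence, with one chiral and one achiral fragment.
- Demand: an electron-rich, di-ortho-substituted aldehyde must condense with a ketone that sits as its phenoxide, and the product must not close to the isomeric flavanone.

**8 ⇒ 6 ⇒ 5.**
- Bonds: C8–CHO, then C8–Br.
- Reason: a halogen placed by electrophilic substitution fixes the site, and halogen–metal exchange transfers that regiochemistry to carbon without acid.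
- Gain: return to an unsubstituted ring A.
- Demand: bromination must choose C8 over C6 and stop at one bromine.

**5 ⇒ 4 ⇒ 1.**
- Bonds: three O–CH2Ph bonds, then restoration of the C4 carbonyl in place of CH2.
- Reason: the whole flavan skeleton with C2 (S) is available in 1. The ranking O1 > C1' > C3 > H at C2 does not change when C4=O becomes CH2, so the descriptor stays S.
- Gain: the stereocentre and fifteen carbons come from one purchased compound.
- Demand: the carbonyl must go before any prolonged contact with base, because the flavanone racemises by ring opening. The 4'-OH must be capped quickly afterwards.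

**10 ⇒ 9.**
- Bonds: two O–CH2Ph bonds.
- Reason: the hydrogen-bonded ortho hydroxyl is left over by itself.
- Gain: a commercial C8 unit.
- Demand: O- over C-alkylation, and a stop after two alkylations.

## Other disconnections considered

**Alternative 1:**
- Cut: flavan O1–C2.
- Forward step: a chiral phosphoric acid would ionise the racemic benzylic carbinol A1 to the para-quinone methide A2. The phenol on the future C8a would then add to the methide carbon in the 1,6-sense and close the dihydropyran to give A3.
- In favour: both enantiomers of A1 pass through one planar intermediate, so the configuration comes from a catalyst and not from a purchased flavanone whose optical purity must be trusted. The stereocentre is also made late and never meets organolithium, hydroxide or oxidant. Catalytic asymmetric 1,6-oxa-additions to quinone methides made in situ are an established reaction class.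
- Against: A3 necessarily keeps a free 4'-OH, so the same acid can reopen O1–C2 and the selectivity is exposed to thermodynamic erosion. The attacking hydroxyl sits next to the carbon bearing the flavone, so the catalyst pocket must hold a large, rotationally restricted neighbour, and the axis makes the transition states diastereomeric. Three free and four benzylated phenols call for orthogonal protection.
- On structure: this plan solves the stereocentre, which the chosen plan buys, but A1 already contains the C3–C8 bond, so the main difficulty is left to another method.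
- On mechanism: it uses on purpose the ionisation that the chosen plan must suppress. It is the better plan in its independence from the chiral pool and the weaker one in reversibility.
- On step economy: chain attachment at C4a, differentiated protection and a separate 3-arylflavone synthesis should exceed nine steps. The end-game of one hydrogenolysis is equal.

**Alternative 2:**
- Cut: C4–C4a and C8a–O1.
- Forward step: palladium/norbornene cooperative catalysis (Catellani reaction) would join the aryl iodide A4 with the bromo alcohol A5. The sequence is oxidative addition, norbornene insertion, palladation of the C4a–H bond, alkylation through tetravalent palladium, norbornene extrusion, and C–O reductive elimination from divalent palladium. The product A6 is identical with 16.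
- In favour: two bonds and a ring form in one step. The C–O bond at the stereocentre is never broken, so (S)-A5 maps onto (2S). A5 is accessible by asymmetric ketone reduction. The existing ortho substituent supplies the ortho effect that such cycles need.
- Against: A4 is an electron-rich iodide beside a very large group, so oxidative addition and insertion should be slow. The C–H bond to be palladated lies between the carbon–iodine carbon and C5–OBn and is buttressed. A secondary benzylic palladium alkoxide can undergo β-hydride elimination to a ketone instead of the slow C–O reductive elimination. A5 can also cyclise or eliminate under carbonate.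
- On structure: A4 again contains the hindered bond, so the problem is moved and not removed.
- On mechanism: a long catalytic cycle with several exits compares poorly with a single intramolecular shift.
- On step economy: from A4 onwards it is the equal or the better of the chosen plan, with one step to the penultimate compound, and the source of chirality is of equal quality. Counted from commercial materials the advantage is lost.

**Alternative 3:**
- Cut: C3–C4 and O1–C2.
- Forward step: a chiral phosphoric acid would dehydrate the ortho-hydroxybenzyl alcohol A7 to the ortho-quinone methide A8. This would take up 4-benzyloxystyrene A9 in an inverse-demand hetero-Diels–Alder reaction to give A10.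
- In favour: the dihydropyran is assembled in one step from a commercial alkene. The polarity of the partners dictates the 2-aryl regiochemistry. The symmetric dihydroxyaryl ring that precedes A7 makes the site of hydroxymethylation unambiguous.
- Against: A8 has an unsubstituted methide terminus, so it is highly reactive and prone to self-addition or capture by phenols. The new stereocentre forms at the styrene carbon, far from where the catalyst binds. A stepwise path through a 4-benzyloxybenzyl cation would blur facial control. Hydroxymethylation of such an electron-rich ring tends to run on to diarylmethanes.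
- On structure: it is the better plan for building flavan ring C from simple parts, but it presupposes the tetra-ortho bond.
- On mechanism: both plans depend on cations stabilised by oxygenated arenes, yet the chosen one creates no stereocentre in its difficult step, which makes it more predictable.
- On step economy: the ring-forming step is shorter than steps 1 to 4 of the chosen route, while the 3-arylflavone core must still be made, so the total should not be lower. The final deprotection is equal.

Key step: step 7

Assumption: the structure assigns only flavan C2 (S) and leaves the hindered C3–C8 axis undefined, so rotamers about this bond are treated as one compound (to be separated or thermally equilibrated at 17 if they prove separable); 1 is taken as the single (S)-enantiomer, with its enantiopurity checked by chiral HPLC before use.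

## Steps

Step 1
Reactants: 1 (S)-naringenin, (2S)-5,7-dihydroxy-2-(4-hydroxyphenyl)chroman-4-one
Product: 4 (2S)-2-(4-hydroxyphenyl)chroman-5,7-diol, via naringenin tris(ethyl carbonate) 2 (not isolated), via 5-hydroxyflavan 7,4'-bis(ethyl carbonate) 3 (not isolated)
Conditions: ClCO2Et (3.5 equiv), Et3N, THF, 0 °C; filter; NaBH4, THF–H2O, 0 °C → rt; 1 M NaOH, 0 °C, brief; work-up at pH 6
Reagents that add atoms: none
Why: Reductive deoxygenation of an ortho-acyloxyaryl ketone: NaBH4 reduces C4=O, the alkoxide takes over the neighbouring 5-O-carbonate, the freed 5-phenoxide expels ethyl carbonate, and the resulting ortho-quinone methide accepts a second hydride at C4. C2 is not involved, and fast acylation at 0 °C followed by fast reduction leaves little time for base-induced opening of the flavanone. The cold, short hydroxide treatment removes the two remaining carbonates with minimal para-quinone methide opening.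

Step 2
Reactants: 4 (2S)-2-(4-hydroxyphenyl)chroman-5,7-diol
Product: 5 (2S)-5,7-bis(benzyloxy)-2-[4-(benzyloxy)phenyl]chroman
Conditions: BnBr (3.3 equiv), K2CO3, DMF, 0 °C → rt
Reagents that add atoms: benzyl bromide, BrCc1ccccc1
Why: Threefold Williamson etherification, as used for polyhydroxyflavans without loss of configuration at C2. A weak base and low temperature keep the 4'-phenoxide short-lived, so O-alkylation outruns quinone methide opening of O1–C2. Once the 4'-oxygen is benzylated this racemisation path is closed for the rest of the route.

Step 3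
Reactants: 5 (2S)-5,7-bis(benzyloxy)-2-[4-(benzyloxy)phenyl]chroman
Product: 6 (2S)-5,7-bis(benzyloxy)-2-[4-(benzyloxy)phenyl]-8-bromochroman
Conditions: NBS (1.0 equiv), CH2Cl2, −78 °C → 0 °C
Reagents that add atoms: N-bromosuccinimide, O=C1CCC(=O)N1Br
Why: Electrophilic aromatic bromination, with ring A by far the most electron-rich ring. C8 lies between 7-OBn and the tied-back ring oxygen O1 and is less shielded than C6, which lies between two freely rotating benzyloxy groups; this is the site preference known for 5,7-di-O-benzylated flavans. One equivalent at low temperature avoids double bromination.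

Step 4
Reactants: 6 (2S)-5,7-bis(benzyloxy)-2-[4-(benzyloxy)phenyl]-8-bromochroman
Product: 8 (2S)-5,7-bis(benzyloxy)-2-[4-(benzyloxy)phenyl]chroman-8-carbaldehyde, via 8-lithioflavan 7 (not isolated)
Conditions: n-BuLi (1.1 equiv), THF, −78 °C; DMF, −78 °C → 0 °C; aq NH4Cl
Reagents that add atoms: N,N-dimethylformamide, CN(C)C=O
Why: Bromine–lithium exchange followed by Bouveault-type formylation. At −78 °C the exchange is faster than benzylic deprotonation or Wittig rearrangement of the benzyl ethers. The position of the halogen fixes the position of the formyl group without any acid.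

Step 5
Reactants: 9 2',4',6'-trihydroxyacetophenone
Product: 10 1-[2,4-bis(benzyloxy)-6-hydroxyphenyl]ethanone
Conditions: BnBr (2.05 equiv), K2CO3, DMF, rt
Reagents that add atoms: benzyl bromide, BrCc1ccccc1
Why: Selective Williamson etherification. After the para and one ortho hydroxyl have reacted, the last ortho hydroxyl is locked to the carbonyl by a hydrogen bond and is the least nucleophilic, so it stays free with two equivalents of halide.

Step 6
Reactants: 8 (2S)-5,7-bis(benzyloxy)-2-[4-(benzyloxy)phenyl]chroman-8-carbaldehyde, 10 1-[2,4-bis(benzyloxy)-6-hydroxyphenyl]ethanone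
Product: 11 (E)-1-[2,4-bis(benzyloxy)-6-hydroxyphenyl]-3-[(2S)-5,7-bis(benzyloxy)-2-(4-benzyloxyphenyl)chroman-8-yl]prop-2-en-1-one
Conditions: KOH (50 % aq), EtOH–THF, rt → 40 °C, Ar
Reagents that add atoms: none
Why: Claisen–Schmidt condensation (crossed aldol with E1cB dehydration). Aldehyde 8 has no α-hydrogen, so only one cross product can form, and the (E)-enone is the thermodynamic isomer. 2,4,6-Trialkoxybenzaldehydes are slow but competent partners, and the fully benzylated flavan has no base-labile site.

Step 7
Reactants: 11 (E)-1-[2,4-bis(benzyloxy)-6-hydroxyphenyl]-3-[(2S)-5,7-bis(benzyloxy)-2-(4-benzyloxyphenyl)chroman-8-yl]prop-2-en-1-one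
Product: 13 5,7-bis(benzyloxy)-3-[(2S)-5,7-bis(benzyloxy)-2-(4-benzyloxyphenyl)chroman-8-yl]chromen-4-one, via dimethyl acetal 12 (not isolated)
Conditions: Tl(NO3)3·3H2O (1.1 equiv), MeOH–HC(OMe)3–CH2Cl2, 0 °C → rt; filter; HCl (cat.), MeOH–THF, 40 °C
Reagents that add atoms: none
Why: This is the thallium trinitrate oxidative rearrangement of a 2'-hydroxychalcone to an isoflavone, a 1,2-aryl shift followed by acetal cyclisation. Electrophilic trivalent thallium bonds to Cα of the enone while methanol adds to Cβ, where the developing positive charge is carried by the trioxygenated flavan ring A. Heterolysis of the weak C–Tl bond is assisted by that ring: C8 bridges Cα and Cβ in a phenonium ion and ends on Cα (new bond flavone C3–flavan C8), monovalent thallium leaves as TlNO3, and the methoxy-stabilised cation at Cβ takes up a second methanol to give acetal 12. Catalytic acid then ionises 12 to an oxocarbenium ion, the 2'-hydroxyl adds to it in a 6-exo-trig closure (new bond O1–C2, ring C of the flavone), and loss of the second methanol gives the pyranone 13. No lasting stereocentre is created: Cα of 12 is stereogenic, forms as a mixture and becomes planar again, while flavan C2 is a spectator. Migration selectivity is secured because the only competitors are hydrogen and the electron-poor aroyl group, both far poorer migrating groups than an aryl ring with two ortho oxygens and one para oxygen, and the same donor strength steers 2'-hydroxychalcones away from aurone or flavone formation. Chemoselectivity for the alkene over the electron-rich arenes rests on its push–pull activation, on a near-stoichiometric charge of oxidant and on low temperature. Because the phenol is free, ring closure needs only a trace of acid at mild temperature, which together with the benzylated 4'-oxygen protects the flavan O1–C2 bond and hence the (S) configuration.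

Step 8
Reactants: 13 5,7-bis(benzyloxy)-3-[(2S)-5,7-bis(benzyloxy)-2-(4-benzyloxyphenyl)chroman-8-yl]chromen-4-one, 14 1-(benzyloxy)-4-iodobenzene
Product: 16 5,7-bis(benzyloxy)-2-[4-(benzyloxy)phenyl]-3-[(2S)-5,7-bis(benzyloxy)-2-(4-benzyloxyphenyl)chroman-8-yl]chromen-4-one, via chromon-2-ylzinc chloride 15 (not isolated)
Conditions: TMPZnCl·LiCl (1.5 equiv; TMP = 2,2,6,6-tetramethylpiperidide), THF, 25 °C; then 14, Pd(OAc)2 (5 mol %), SPhos (10 mol %), THF, 50 °C
Reagents that add atoms: none
Why: C–H zincation of a chromone with a hindered zinc amide followed by Negishi coupling. With C3 blocked, C2–H (vinylic, next to O1 and β to the carbonyl) is the only acidic ring C–H, and the mild zinc base leaves benzylic CH2, aryl C–H and flavan C2–H untouched. A compact C–Zn nucleophile and a bulky biarylphosphine suit a coupling beside the large C3 substituent, and one operation replaces an addition/dehydrogenation pair.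

Step 9
Reactants: 16 5,7-bis(benzyloxy)-2-[4-(benzyloxy)phenyl]-3-[(2S)-5,7-bis(benzyloxy)-2-(4-benzyloxyphenyl)chroman-8-yl]chromen-4-one
Product: 17 daphnodorin D2, 3-[(2S)-5,7-dihydroxy-2-(4-hydroxyphenyl)chroman-8-yl]-5,7-dihydroxy-2-(4-hydroxyphenyl)chromen-4-one
Conditions: H2 (1 atm), Pd(OH)2/C, THF–MeOH, rt; stop at the calculated uptake
Reagents that add atoms: none
Why: Catalytic hydrogenolysis of six aryl benzyl ethers. Primary O–CH2Ph bonds are cleaved faster than the cyclic secondary O1–C2 bond, as in the deprotection of benzylated flavans and flavan-3-ols, and the tetrasubstituted C2=C3 bond of the flavone is inert. The neutral medium at room temperature gives the freed 4'-hydroxyflavan no path to a quinone methide, so C2 stays (S).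

## Compound list

1 | (S)-naringenin, (2S)-5,7-dihydroxy-2-(4-hydroxyphenyl)chroman-4-one | O=C1C[C@@H](c2ccc(O)cc2)Oc2cc(O)cc(O)c12 | starting material
2 | (S)-naringenin 5,7,4'-tris(ethyl carbonate) | O=C1C[C@@H](c2ccc(OC(=O)OCC)cc2)Oc2cc(OC(=O)OCC)cc(OC(=O)OCC)c12 | intermediate
3 | ethyl 4-[(2S)-7-(ethoxycarbonyloxy)-5-hydroxychroman-2-yl]phenyl carbonate | CCOC(=O)Oc1cc(O)c2c(c1)O[C@H](c1ccc(OC(=O)OCC)cc1)CC2 | intermediate
4 | (2S)-2-(4-hydroxyphenyl)chroman-5,7-diol | Oc1cc(O)c2c(c1)O[C@H](c1ccc(O)cc1)CC2 | intermediate
5 | (2S)-5,7-bis(benzyloxy)-2-[4-(benzyloxy)phenyl]chroman | c1c(OCc4ccccc4)cc(OCc4ccccc4)c2c1O[C@H](c1ccc(OCc4ccccc4)cc1)CC2 | intermediate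
6 | (2S)-5,7-bis(benzyloxy)-2-[4-(benzyloxy)phenyl]-8-bromochroman | Brc1c(OCc4ccccc4)cc(OCc4ccccc4)c2c1O[C@H](c1ccc(OCc4ccccc4)cc1)CC2 | intermediate
7 | [(2S)-5,7-bis(benzyloxy)-2-(4-benzyloxyphenyl)chroman-8-yl]lithium | [Li]c1c(OCc4ccccc4)cc(OCc4ccccc4)c2c1O[C@H](c1ccc(OCc4ccccc4)cc1)CC2 | intermediate
8 | (2S)-5,7-bis(benzyloxy)-2-[4-(benzyloxy)phenyl]chroman-8-carbaldehyde | O=Cc1c(OCc4ccccc4)cc(OCc4ccccc4)c2c1O[C@H](c1ccc(OCc4ccccc4)cc1)CC2 | intermediate
9 | 2',4',6'-trihydroxyacetophenone | CC(=O)c1c(O)cc(O)cc1O | starting material
10 | 1-[2,4-bis(benzyloxy)-6-hydroxyphenyl]ethanone | CC(=O)c1c(O)cc(OCc2ccccc2)cc1OCc1ccccc1 | intermediate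
11 | (E)-1-[2,4-bis(benzyloxy)-6-hydroxyphenyl]-3-[(2S)-5,7-bis(benzyloxy)-2-(4-benzyloxyphenyl)chroman-8-yl]prop-2-en-1-one | O=C(/C=C/c1c(OCc4ccccc4)cc(OCc4ccccc4)c2c1O[C@H](c1ccc(OCc4ccccc4)cc1)CC2)c1c(O)cc(OCc4ccccc4)cc1OCc1ccccc1 | intermediate
12 | 1-[2,4-bis(benzyloxy)-6-hydroxyphenyl]-2-[(2S)-5,7-bis(benzyloxy)-2-(4-benzyloxyphenyl)chroman-8-yl]-3,3-dimethoxypropan-1-one (both epimers at C2 of the propanone) | COC(OC)C(C(=O)c1c(O)cc(OCc4ccccc4)cc1OCc1ccccc1)c1c(OCc4ccccc4)cc(OCc4ccccc4)c2c1O[C@H](c1ccc(OCc4ccccc4)cc1)CC2 | intermediate
13 | 5,7-bis(benzyloxy)-3-[(2S)-5,7-bis(benzyloxy)-2-(4-benzyloxyphenyl)chroman-8-yl]chromen-4-one | O=c1c(-c2c(OCc4ccccc4)cc(OCc4ccccc4)c3c2O[C@H](c2ccc(OCc4ccccc4)cc2)CC3)coc2cc(OCc4ccccc4)cc(OCc4ccccc4)c12 | intermediate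
14 | 1-(benzyloxy)-4-iodobenzene | Ic1ccc(OCc2ccccc2)cc1 | starting material
15 | {5,7-bis(benzyloxy)-3-[(2S)-5,7-bis(benzyloxy)-2-(4-benzyloxyphenyl)chroman-8-yl]-4-oxochromen-2-yl}zinc chloride | O=c1c(-c2c(OCc4ccccc4)cc(OCc4ccccc4)c3c2O[C@H](c2ccc(OCc4ccccc4)cc2)CC3)c([Zn]Cl)oc2cc(OCc4ccccc4)cc(OCc4ccccc4)c12 | intermediate
16 | daphnodorin D2 hexabenzyl ether, (2S) | O=c1c(-c2c(OCc4ccccc4)cc(OCc4ccccc4)c3c2O[C@H](c2ccc(OCc4ccccc4)cc2)CC3)c(-c2ccc(OCc4ccccc4)cc2)oc2cc(OCc4ccccc4)cc(OCc4ccccc4)c12 | intermediate
17 | daphnodorin D2, (2S) | O=c1c(-c2c(O)cc(O)c3c2O[C@H](c2ccc(O)cc2)CC3)c(-c2ccc(O)cc2)oc2cc(O)cc(O)c12 | target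

## Step count and least certain steps

Total step count: 9. Longest linear sequence: 8 steps (steps 1–4 and 6–9, from 1 to 17). Step 5 is the only side-branch step.

**Step 7 (key step).** Three failures are most likely.
- Oxidation, thallation or nitration of the electron-rich rings may compete with attack on the alkene.
- The free 2'-hydroxyl may add to the activated alkene before the aryl group has moved.
- The liberated nitric acid may ionise the flavan O1–C2 bond, with erosion of enantiopurity.

All three follow from the number of strongly donating arenes in 11. Thallium salts also demand strict containment.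

The fallback gives up the migration and forms the same C3–C8 bond by Suzuki–Miyaura coupling while chromone C2 still carries hydrogen, so only three ortho positions are filled. It sets out from 10 and 6 and comes back at 13. Compound 10 is condensed with N,N-dimethylformamide dimethyl acetal to the enaminone (E)-1-[2,4-bis(benzyloxy)-6-hydroxyphenyl]-3-(dimethylamino)prop-2-en-1-one F1. Iodine then closes and iodinates this to 5,7-bis(benzyloxy)-3-iodochromen-4-one F2. Compound 6 is lithiated as in step 4 (7) and quenched with 2-isopropoxy-4,4,5,5-tetramethyl-1,3,2-dioxaborolane to give (2S)-5,7-bis(benzyloxy)-2-[4-(benzyloxy)phenyl]-8-(4,4,5,5-tetramethyl-1,3,2-dioxaborolan-2-yl)chroman F3. Finally F2 and F3 are coupled with Pd(OAc)2, SPhos and K3PO4 in toluene–water to give 13.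

**Step 8.** Metalation may be incomplete, because the dialkoxy-substituted chromone is less acidic than the parent. Transmetalation and reductive elimination beside the bulky C3 aryl group may be slow, so that protonation on work-up simply returns 13. The product may also appear as slowly interconverting rotamers, which complicates analysis.

The fallback builds the C2–aryl bond by nucleophilic addition instead of C–H metalation. It sets out from 13 and 14 and comes back at 16. Compound 14 is converted with iPrMgCl·LiCl into 4-(benzyloxy)phenylmagnesium chloride F4. In the presence of CuBr·SMe2 and Me3SiCl in THF at −78 → −20 °C, F4 adds to C2 of 13 and is trapped as 5,7-bis(benzyloxy)-2-[4-(benzyloxy)phenyl]-3-[(2S)-5,7-bis(benzyloxy)-2-(4-benzyloxyphenyl)chroman-8-yl]-4-(trimethylsilyloxy)-2H-chromene F5. Saegusa–Ito dehydrogenation of F5 with Pd(OAc)2 in MeCN–THF restores the C2=C3 bond and gives 16.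

**Step 1.** Enantiopurity may erode in two ways: by reversible opening of the flavanone ring (retro-oxa-Michael) before the ketone is reduced, and by para-quinone methide opening of the flavan while the 4'-phenoxide is present during carbonate cleavage. The reduction may also stall at the benzylic alcohol stage.

The fallback caps the 4'- and 7-oxygens first under neutral conditions, so that no 4'-phenoxide ever exists on the flavan. It sets out from 1 and comes back at 5. Mitsunobu etherification of 1 (BnOH, PPh3, DIAD, THF, 0 °C) spares the hydrogen-bonded 5-OH and gives (2S)-7-(benzyloxy)-2-[4-(benzyloxy)phenyl]-5-hydroxychroman-4-one F6. Ethyl chloroformate and Et3N convert this into the 5-O-ethoxycarbonyl derivative (2S)-7-(benzyloxy)-2-[4-(benzyloxy)phenyl]-4-oxochroman-5-yl ethyl carbonate F7. NaBH4 in aqueous THF reduces F7 by the same quinone methide path to (2S)-7-(benzyloxy)-2-[4-(benzyloxy)phenyl]chroman-5-ol F8. Benzylation of F8 (BnBr, K2CO3, DMF) gives 5.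

**Step 6.** The condensation may be slow because the ketone is present as its phenoxide and the aldehyde is hindered and strongly donor-substituted. Long exposure to base then allows oxa-Michael closure of the product to the isomeric flavanone.

The fallback removes the phenoxide from the nucleophile. It sets out from 10 and 8 and comes back at 11. Compound 10 is masked (MOMCl, iPr2NEt, CH2Cl2) as 1-[2,4-bis(benzyloxy)-6-(methoxymethoxy)phenyl]ethanone F9. The neutral ketone F9 is condensed with 8 (KOH, EtOH–THF) to (E)-1-[2,4-bis(benzyloxy)-6-(methoxymethoxy)phenyl]-3-[(2S)-5,7-bis(benzyloxy)-2-(4-benzyloxyphenyl)chroman-8-yl]prop-2-en-1-one F10, which cannot cyclise. Brief treatment of F10 with catalytic HCl in MeOH–THF at 40 °C frees the phenol and gives 11.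

## Further compounds

F1 | step 7 | (E)-1-[2,4-bis(benzyloxy)-6-hydroxyphenyl]-3-(dimethylamino)prop-2-en-1-one | CN(C)/C=C/C(=O)c1c(O)cc(OCc2ccccc2)cc1OCc1ccccc1
F2 | step 7 | 5,7-bis(benzyloxy)-3-iodochromen-4-one | O=c1c(I)coc2cc(OCc3ccccc3)cc(OCc3ccccc3)c12
F3 | step 7 | (2S)-5,7-bis(benzyloxy)-2-[4-(benzyloxy)phenyl]-8-(4,4,5,5-tetramethyl-1,3,2-dioxaborolan-2-yl)chroman | CC1(C)OB(OC1(C)C)c1c(OCc4ccccc4)cc(OCc4ccccc4)c2c1O[C@H](c1ccc(OCc4ccccc4)cc1)CC2
F4 | step 8 | 4-(benzyloxy)phenylmagnesium chloride | Cl[Mg]c1ccc(OCc2ccccc2)cc1
F5 | step 8 | 5,7-bis(benzyloxy)-2-[4-(benzyloxy)phenyl]-3-[(2S)-5,7-bis(benzyloxy)-2-(4-benzyloxyphenyl)chroman-8-yl]-4-(trimethylsilyloxy)-2H-chromene (both epimers at chromene C2) | C[Si](C)(C)OC1=C(c2c(OCc4ccccc4)cc(OCc4ccccc4)c3c2O[C@H](c2ccc(OCc4ccccc4)cc2)CC3)C(c2ccc(OCc4ccccc4)cc2)Oc2cc(OCc4ccccc4)cc(OCc4ccccc4)c12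
F6 | step 1 | (2S)-7-(benzyloxy)-2-[4-(benzyloxy)phenyl]-5-hydroxychroman-4-one | O=C1C[C@@H](c2ccc(OCc3ccccc3)cc2)Oc2cc(OCc3ccccc3)cc(O)c12
F7 | step 1 | (2S)-7-(benzyloxy)-2-[4-(benzyloxy)phenyl]-4-oxochroman-5-yl ethyl carbonate | O=C1C[C@@H](c2ccc(OCc3ccccc3)cc2)Oc2cc(OCc3ccccc3)cc(OC(=O)OCC)c12
F8 | step 1 | (2S)-7-(benzyloxy)-2-[4-(benzyloxy)phenyl]chroman-5-ol | c1c(OCc4ccccc4)cc(O)c2c1O[C@H](c1ccc(OCc4ccccc4)cc1)CC2
F9 | step 6 | 1-[2,4-bis(benzyloxy)-6-(methoxymethoxy)phenyl]ethanone | CC(=O)c1c(OCOC)cc(OCc2ccccc2)cc1OCc1ccccc1
F10 | step 6 | (E)-1-[2,4-bis(benzyloxy)-6-(methoxymethoxy)phenyl]-3-[(2S)-5,7-bis(benzyloxy)-2-(4-benzyloxyphenyl)chroman-8-yl]prop-2-en-1-one | O=C(/C=C/c1c(OCc4ccccc4)cc(OCc4ccccc4)c2c1O[C@H](c1ccc(OCc4ccccc4)cc1)CC2)c1c(OCOC)cc(OCc4ccccc4)cc1OCc1ccccc1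
A1 | alternative 1 | 5,7-bis(benzyloxy)-2-[4-(benzyloxy)phenyl]-3-{4-(benzyloxy)-2,6-dihydroxy-3-[3-hydroxy-3-(4-hydroxyphenyl)propyl]phenyl}chromen-4-one (racemic carbinol) | O=c1c(-c2c(O)cc(OCc4ccccc4)c(CCC(O)c3ccc(O)cc3)c2O)c(-c2ccc(OCc4ccccc4)cc2)oc2cc(OCc4ccccc4)cc(OCc4ccccc4)c12
A2 | alternative 1 | para-quinone methide derived from A1 | O=c1c(-c2c(O)cc(OCc4ccccc4)c(CCC=C3C=CC(=O)C=C3)c2O)c(-c2ccc(OCc4ccccc4)cc2)oc2cc(OCc4ccccc4)cc(OCc4ccccc4)c12
A3 | alternative 1 | daphnodorin D2 tetrabenzyl ether with flavan 7-OH and 4'-OH free, (2S) | O=c1c(-c2c(O)cc(OCc4ccccc4)c3c2O[C@H](c2ccc(O)cc2)CC3)c(-c2ccc(OCc4ccccc4)cc2)oc2cc(OCc4ccccc4)cc(OCc4ccccc4)c12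
A4 | alternative 2 | 5,7-bis(benzyloxy)-2-[4-(benzyloxy)phenyl]-3-[2,4-bis(benzyloxy)-6-iodophenyl]chromen-4-one | O=c1c(-c2c(OCc4ccccc4)cc(OCc4ccccc4)cc2I)c(-c2ccc(OCc4ccccc4)cc2)oc2cc(OCc4ccccc4)cc(OCc4ccccc4)c12
A5 | alternative 2 | (S)-1-[4-(benzyloxy)phenyl]-3-bromopropan-1-ol | O[C@H](c1ccc(OCc2ccccc2)cc1)CCBr
A6 | alternative 2 | daphnodorin D2 hexabenzyl ether, (2S), identical with 16 | O=c1c(-c2c(OCc4ccccc4)cc(OCc4ccccc4)c3c2O[C@H](c2ccc(OCc4ccccc4)cc2)CC3)c(-c2ccc(OCc4ccccc4)cc2)oc2cc(OCc4ccccc4)cc(OCc4ccccc4)c12
A7 | alternative 3 | 5,7-bis(benzyloxy)-2-[4-(benzyloxy)phenyl]-3-[4-(benzyloxy)-2,6-dihydroxy-3-(hydroxymethyl)phenyl]chromen-4-one | O=c1c(-c2c(O)cc(OCc4ccccc4)c(CO)c2O)c(-c2ccc(OCc4ccccc4)cc2)oc2cc(OCc4ccccc4)cc(OCc4ccccc4)c12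
A8 | alternative 3 | ortho-quinone methide derived from A7 | O=c1c(C2=C(O)C=C(OCc4ccccc4)C(=C)C2=O)c(-c2ccc(OCc4ccccc4)cc2)oc2cc(OCc4ccccc4)cc(OCc4ccccc4)c12
A9 | alternative 3 | 4-benzyloxystyrene | C=Cc1ccc(OCc2ccccc2)cc1
A10 | alternative 3 | daphnodorin D2 pentabenzyl ether with flavan 7-OH free, (2S) | O=c1c(-c2c(O)cc(OCc4ccccc4)c3c2O[C@H](c2ccc(OCc4ccccc4)cc2)CC3)c(-c2ccc(OCc4ccccc4)cc2)oc2cc(OCc4ccccc4)cc(OCc4ccccc4)c12
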